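A direct plan would isobutyrylate phloroglucinol A1 to the ketone A2, methylate one ortho hydroxyl to reach A3, C-prenylate this to A4, build the pyranone half A5 separately, and join A4 and A5 through one methylene carbon by way of the methylidene-pyrandione A6.
No stereocentre would be at stake and its one ring closure (the pyranone) would be safe, but three of its steps would only decorate the bought arene A1 one substituent at a time.
Its weakest steps would be:
- the mono-O-methylation of A2, which would have to pick one chelated ortho hydroxyl out of three phenols without close precedent (para-, over- and C-methylation compete);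
- the base-mediated C-prenylation of A3, where O-alkylation, the second free ring carbon and double alkylation would all compete;
- the final methylene bridging, the step one would least like to run on late material, because the transient acceptor A6 would also capture its own precursor A5 and phenol oxygen while the fully built arene is at stake.

**Plan of the new route**
The benzene ring is never substituted; it is made last, from a 2-pyranone (ring A).
The arene is a phloroglucinol, so it can be read as a folded 4-acyl-3,5-dioxo ester: aryl C6–C1–C2 (C1 carries the bridge CH2) is a malonyl unit, and aryl C3–C4–C5 with the isobutyryl group is a 1,3-diketone.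
Closed as a 2-pyranone (lactone C=O = aryl C2, ring O on aryl C4, C4–OH = the future aryl C6–OMe), this chain has only one hydroxyl, the one that must be methylated.
Retrosynthesis cuts aryl C2–C3 (key step), then the hydroxypyranone of the target (ring B: malonyl unit + silyl enol ether), the bridge CH2–CH bond (Michael addition to a methylidenemalonate), ring A (malonyl dichloride + diketone) and the CH2–CH2 bond beside the prenyl olefin (dianion alkylation).
The rings arise in the order A, B, arene; the target has no stereocentre.
Methylation meets a single OH, the prenyl carbon is fixed before any ring exists, and the bridge carbon comes inside a malonate, so neither selective phenol alkylation nor late methylene bridging occurs.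

Key step: step 9

Assumption: in step 2 the unsymmetrical diketone is taken to close the lactone through the enol oxygen of its unbranched ketone (less hindered). The ring isomer with the two acyl groups exchanged would be opened by methoxide in step 9 to the same enolate and so to the same arene, and need not be separated.

Step 1
Reactants: 1 5-methylhexane-2,4-dione; 2 1-bromo-3-methylbut-2-ene
Product: 3 2,9-dimethyldec-8-ene-3,5-dione
Conditions: LiN(i-Pr)2 (2.1 equiv), THF, −78 → 0 °C; 2 (1.0 equiv), −78 °C → rt; aq. NH4Cl
Reagents that add atoms: none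
Why: Alkylation of a 1,3-diketone dianion at its terminal carbon: the second deprotonation occurs at the methyl group rather than at the methine, and this most basic carbanion displaces the allylic bromide (SN2), which fixes the carbon that will carry the prenyl group.

Step 2
Reactants: 3 2,9-dimethyldec-8-ene-3,5-dione; 4 propanedioyl dichloride
Product: 6 4-hydroxy-6-(4-methylpent-3-en-1-yl)-5-(2-methylpropanoyl)-2H-pyran-2-one, via triketo acid chloride 5 (not isolated)
Conditions: 4 (1.0 equiv), Et2O, 0 °C → rt, slow N2 stream to carry off HCl; chromatography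
Reagents that add atoms: none
Why: Pyranone synthesis from a 1,3-diketone and malonyl dichloride, as known for pentane-2,4-dione: one acid chloride acylates the central carbon of the enol, the enol oxygen then closes the lactone (6-exo-trig), and the hydrogen-bonded 5-acyl-4-hydroxy-2-pyranone is the conjugated sink.

Step 3
Reactants: 7 di-tert-butyl propanedioate; 8 paraformaldehyde
Product: 9 di-tert-butyl 2-methylidenepropanedioate
Conditions: (CH2O)n (2 equiv), KOAc (cat.), Cu(OAc)2·H2O (cat.), AcOH, 90–100 °C; distillation
Reagents that add atoms: none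
Why: Knoevenagel condensation of the malonate with formaldehyde and dehydration; the bulky esters make the methylidenemalonate a distillable, storable acceptor.

Step 4
Reactants: 6 4-hydroxy-6-(4-methylpent-3-en-1-yl)-5-(2-methylpropanoyl)-2H-pyran-2-one; 9 di-tert-butyl 2-methylidenepropanedioate
Product: 10 di-tert-butyl 2-{[4-hydroxy-6-(4-methylpent-3-en-1-yl)-5-(2-methylpropanoyl)-2-oxo-2H-pyran-3-yl]methyl}propanedioate
Conditions: 9 (1.1 equiv), Et3N (0.1 equiv), CH2Cl2, 0 °C → rt
Reagents that add atoms: none
Why: Michael addition of C3 of the 4-hydroxy-2-pyranone (a vinylogous acid that reacts at carbon, as 4-hydroxycoumarins do with alkylidenemalonates) to an isolated, non-enolisable acceptor, which places exactly one methylene carbon between ring A and a malonate; the tert-butyl esters prevent lactonisation by the 4-OH.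

Step 5
Reactants: 10 di-tert-butyl 2-{[4-hydroxy-6-(4-methylpent-3-en-1-yl)-5-(2-methylpropanoyl)-2-oxo-2H-pyran-3-yl]methyl}propanedioate
Product: 11 di-tert-butyl 2-{[4-methoxy-6-(4-methylpent-3-en-1-yl)-5-(2-methylpropanoyl)-2-oxo-2H-pyran-3-yl]methyl}propanedioate
Conditions: Me2SO4 (1.2 equiv), K2CO3 (1.1 equiv), acetone, rt
Reagents that add atoms: dimethyl sulfate, COS(=O)(=O)OC
Why: Williamson O-methylation of the only hydroxyl in the molecule: the potassium salt of a 4-hydroxy-2-pyranone is alkylated by dimethyl sulfate at the 4-oxygen (the usual 4-methoxy-2-pyranone outcome), and the single equivalent of carbonate is consumed by this acidic OH before the hindered malonate C–H is touched.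

Step 6
Reactants: 11 di-tert-butyl 2-{[4-methoxy-6-(4-methylpent-3-en-1-yl)-5-(2-methylpropanoyl)-2-oxo-2H-pyran-3-yl]methyl}propanedioate
Product: 12 2-{[4-methoxy-6-(4-methylpent-3-en-1-yl)-5-(2-methylpropanoyl)-2-oxo-2H-pyran-3-yl]methyl}propanedioic acid
Conditions: Me3SiOTf (2.5 equiv), 2,6-lutidine (3 equiv), CH2Cl2, 0 °C; then H2O, extraction at pH 3, kept cold
Reagents that add atoms: none
Why: Cleavage of tert-butyl esters by a silyl triflate (O-silylation, loss of isobutene, silyl esters hydrolysed on work-up) under buffered, non-protic conditions that spare the trisubstituted olefin and the vinylogous ester.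

Step 7
Reactants: 13 pentan-3-one
Product: 14 (Z)-trimethyl(pent-2-en-3-yloxy)silane
Conditions: Me3SiOTf (1.1 equiv), Et3N (1.3 equiv), Et2O, 0 °C → rt; pentane extraction, distillation
Reagents that add atoms: trimethylsilyl trifluoromethanesulfonate, C[Si](C)(C)OS(=O)(=O)C(F)(F)F
Why: Soft enolisation and O-silylation of a symmetric ketone (silyl enol ether formation); both geometric isomers lead to the same pyranone.

Step 8
Reactants: 12 2-{[4-methoxy-6-(4-methylpent-3-en-1-yl)-5-(2-methylpropanoyl)-2-oxo-2H-pyran-3-yl]methyl}propanedioic acid; 14 (Z)-trimethyl(pent-2-en-3-yloxy)silane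
Product: 17 6-ethyl-4-hydroxy-3-{[4-methoxy-6-(4-methylpent-3-en-1-yl)-5-(2-methylpropanoyl)-2-oxo-2H-pyran-3-yl]methyl}-5-methyl-2H-pyran-2-one, via malonyl dichloride 15 (not isolated), via diketo acid chloride 16 (not isolated)
Conditions: 1-chloro-N,N,2-trimethylprop-1-en-1-amine (2.2 equiv), CH2Cl2, 0 °C → rt; then 14 (1.2 equiv), Et2O, −78 °C → rt; pH 7 buffer
Reagents that add atoms: none
Why: The neutral α-chloroenamine turns the malonic acid into its dichloride without free HCl; the dichloride acylates the silyl enol ether at carbon (loss of Me3SiCl) and the enol oxygen closes the lactone (6-exo-trig), the known synthesis of 3-substituted 4-hydroxy-2-pyranones from malonyl dichlorides and silyl enol ethers.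

Step 9
Reactants: 17 6-ethyl-4-hydroxy-3-{[4-methoxy-6-(4-methylpent-3-en-1-yl)-5-(2-methylpropanoyl)-2-oxo-2H-pyran-3-yl]methyl}-5-methyl-2H-pyran-2-one
Product: 20 3-{[2,4-dihydroxy-6-methoxy-3-(3-methylbut-2-en-1-yl)-5-(2-methylpropanoyl)phenyl]methyl}-6-ethyl-4-hydroxy-5-methyl-2H-pyran-2-one, via open-chain enoate 18 (not isolated), via cyclohexadienone 19 (not isolated)
Conditions: NaOMe (6 equiv), MeOH, 0 °C → rt, argon; MeOH exchanged for THF, t-BuOK (4 equiv), 0 → 40 °C; cold 1 M HCl to pH 4, EtOAc
Reagents that add atoms: none
Why: Proposed new method: methoxide opens the acyl-activated 4-methoxy-2-pyranone (ring A) at the lactone carbonyl, as in the known methanolysis of 4-methoxy-6-methyl-2-pyranone to a 3-methoxy-5-oxo-2-enoate, giving the (E)-enoate 18 in which the ester and the 1,3-diketonate are held cis on the former ring double bond; in the aprotic, more basic second stage the terminal α-carbon of the diketonate (the former 6-CH2) attacks this ester in an intramolecular Claisen condensation (6-enolendo-exo-trig), methoxide leaves, and dienone 19 tautomerises to the phenoxide, the thermodynamic sink. The closest known reaction types are the Claisen-mode cyclisation of polyketo esters and of 6-(2-oxoalkyl)-2-pyranones to acylphloroglucinols, the base-induced closure of 3-methoxy-5-oxo-enoates to phloroglucinol monomethyl ethers, and the acylation of 1,3-diketone dianions by esters at the terminal carbon. No stereocentre is formed. The step needs C–C closure through the CH2 and not through the isopropyl methine or an oxygen: closure through the methine would give a gem-dimethyl trione that cannot aromatise and reverts by retro-Claisen, O-closure only regenerates a pyranone, and no aldol mode competes because the α-carbon of the ester is fully substituted and locked in the enol ether. Ring B is protected as its 4-oxido anion, the methoxy group can only exchange degenerately with methoxide, and any cyclic ether formed by attack of the ring B oxygen on the methoxy-bearing carbon should be reopened by methoxide at that same, more electrophilic carbon. The pyranone thereby fixes all six arene substituents at once: lactone carbonyl and ring oxygen become the two free hydroxyls, the 4-methoxy group becomes the aryl methyl ether, and the acyl, prenyl and bridge carbons keep their places.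

**Compound list**
1 | 5-methylhexane-2,4-dione | CC(C)C(=O)CC(C)=O | starting material
2 | 1-bromo-3-methylbut-2-ene | CC(C)=CCBr | starting material
3 | 2,9-dimethyldec-8-ene-3,5-dione | CC(C)C(=O)CC(=O)CCC=C(C)C | intermediate
4 | propanedioyl dichloride | O=C(Cl)CC(=O)Cl | starting material
5 | 9-methyl-4-(2-methylpropanoyl)-3,5-dioxodec-8-enoyl chloride (enolising) | CC(C)C(=O)C(C(=O)CC(=O)Cl)C(=O)CCC=C(C)C | intermediate (not isolated)
6 | 4-hydroxy-6-(4-methylpent-3-en-1-yl)-5-(2-methylpropanoyl)-2H-pyran-2-one | CC(C)C(=O)c1c(O)cc(=O)oc1CCC=C(C)C | intermediate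
7 | di-tert-butyl propanedioate | CC(C)(C)OC(=O)CC(=O)OC(C)(C)C | starting material
8 | paraformaldehyde (as formaldehyde) | C=O | starting material
9 | di-tert-butyl 2-methylidenepropanedioate | C=C(C(=O)OC(C)(C)C)C(=O)OC(C)(C)C | intermediate
10 | di-tert-butyl 2-{[4-hydroxy-6-(4-methylpent-3-en-1-yl)-5-(2-methylpropanoyl)-2-oxo-2H-pyran-3-yl]methyl}propanedioate | CC(C)C(=O)c1c(O)c(CC(C(=O)OC(C)(C)C)C(=O)OC(C)(C)C)c(=O)oc1CCC=C(C)C | intermediate
11 | di-tert-butyl 2-{[4-methoxy-6-(4-methylpent-3-en-1-yl)-5-(2-methylpropanoyl)-2-oxo-2H-pyran-3-yl]methyl}propanedioate | CC(C)C(=O)c1c(OC)c(CC(C(=O)OC(C)(C)C)C(=O)OC(C)(C)C)c(=O)oc1CCC=C(C)C | intermediate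
12 | 2-{[4-methoxy-6-(4-methylpent-3-en-1-yl)-5-(2-methylpropanoyl)-2-oxo-2H-pyran-3-yl]methyl}propanedioic acid | CC(C)C(=O)c1c(OC)c(CC(C(=O)O)C(=O)O)c(=O)oc1CCC=C(C)C | intermediate
13 | pentan-3-one | CCC(=O)CC | starting material
14 | (Z)-trimethyl(pent-2-en-3-yloxy)silane | C/C=C(/CC)O[Si](C)(C)C | intermediate
15 | 2-{[4-methoxy-6-(4-methylpent-3-en-1-yl)-5-(2-methylpropanoyl)-2-oxo-2H-pyran-3-yl]methyl}propanedioyl dichloride | CC(C)C(=O)c1c(OC)c(CC(C(=O)Cl)C(=O)Cl)c(=O)oc1CCC=C(C)C | intermediate (not isolated)
16 | 2-{[4-methoxy-6-(4-methylpent-3-en-1-yl)-5-(2-methylpropanoyl)-2-oxo-2H-pyran-3-yl]methyl}-4-methyl-3,5-dioxoheptanoyl chloride (enolising) | CCC(=O)C(C)C(=O)C(Cc1c(OC)c(C(=O)C(C)C)c(CCC=C(C)C)oc1=O)C(=O)Cl | intermediate (not isolated)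
17 | 6-ethyl-4-hydroxy-3-{[4-methoxy-6-(4-methylpent-3-en-1-yl)-5-(2-methylpropanoyl)-2-oxo-2H-pyran-3-yl]methyl}-5-methyl-2H-pyran-2-one | CCc1oc(=O)c(Cc2c(OC)c(C(=O)C(C)C)c(CCC=C(C)C)oc2=O)c(O)c1C | intermediate
18 | methyl (2E)-2-[(6-ethyl-4-hydroxy-5-methyl-2-oxo-2H-pyran-3-yl)methyl]-3-methoxy-9-methyl-4-(2-methylpropanoyl)-5-oxodeca-2,8-dienoate (C4 enolising, drawn as the diketone) | COC(=O)/C(Cc1c(O)c(C)c(CC)oc1=O)=C(/OC)C(C(=O)C(C)C)C(=O)CCC=C(C)C | intermediate (not isolated)
19 | 6-ethyl-4-hydroxy-3-{[4-hydroxy-2-methoxy-5-(3-methylbut-2-en-1-yl)-3-(2-methylpropanoyl)-6-oxocyclohexa-1,3-dien-1-yl]methyl}-5-methyl-2H-pyran-2-one (racemic, transient) | CCc1oc(=O)c(CC2=C(OC)C(C(=O)C(C)C)=C(O)C(CC=C(C)C)C2=O)c(O)c1C | intermediate (not isolated)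
20 | 3-{[2,4-dihydroxy-6-methoxy-3-(3-methylbut-2-en-1-yl)-5-(2-methylpropanoyl)phenyl]methyl}-6-ethyl-4-hydroxy-5-methyl-2H-pyran-2-one | CCc1oc(=O)c(Cc2c(O)c(CC=C(C)C)c(O)c(C(=O)C(C)C)c2OC)c(O)c1C | target

**Count and risks**
Total steps: 9. Longest linear sequence: 7 (steps 1, 2, 4, 5, 6, 8, 9).

Steps most likely to fail:

1. Step 9 (proposed new method). The ring opening may stop at the acyclic ester, methoxide may add at the conjugate positions of ring A, and in the closure the hindered methine or retro-Claisen loss of the isobutyryl group may compete. The fallback uses known chemistry in two discrete operations and sets out from 17. Ring A would be opened with Mg(OMe)2 in MeOH at reflux, the known methanolysis of 4-methoxy-2-pyranones, and enoate 18 isolated. Then 18 would be treated with LiN(i-Pr)2 (4.5 equiv) in THF at −78 → 0 °C, so that the terminal carbon of the 1,3-diketone dianion, the most basic site of the polyanion, is acylated by the ester (the known terminal acylation of diketone dianions). This returns to the route at 20 by way of 19. No new compound arises on this way, so the fallback is entered as F0.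

2. Step 8. The HCl set free in the lactonisation may add to the trisubstituted olefin, and acid may promote loss of methanol through attack of the new ring B hydroxyl on the methoxy-bearing carbon of ring A. The fallback sets out from 12 and avoids acid chlorides and the silyl enol ether altogether. The diacid would be converted with C6F5OH and dicyclohexylcarbodiimide (EtOAc, 0 °C) into the bis(pentafluorophenyl) ester F1. Pentan-3-one 13 would then be C-acylated directly under soft enolisation (MgBr2·OEt2, i-Pr2NEt, CH2Cl2, rt), the second active ester closing the lactone. This returns to the route at 17.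

3. Step 2. Either enol oxygen of the unsymmetrical diketone can close the lactone, a second molecule of malonyl dichloride can acylate C3 of the product, and HCl can add to the olefin. The fallback sets out from 3 and separates C-acylation from ring closure. Chelation-controlled C-acylation (MgCl2, pyridine, methyl 3-chloro-3-oxopropanoate, CH2Cl2, 0 °C) should give the triketo ester F2. Lactonisation with DBU in toluene at 80 °C, with loss of methanol, returns to the route at 6. The ring-isomer question stays harmless for the reason given in the assumption.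

**Further compounds**
F0 | step 9 | none | none
F1 | step 8 | bis(pentafluorophenyl) 2-{[4-methoxy-6-(4-methylpent-3-en-1-yl)-5-(2-methylpropanoyl)-2-oxo-2H-pyran-3-yl]methyl}propanedioate | CC(C)C(=O)c1c(OC)c(CC(C(=O)Oc2c(F)c(F)c(F)c(F)c2F)C(=O)Oc2c(F)c(F)c(F)c(F)c2F)c(=O)oc1CCC=C(C)C
F2 | step 2 | methyl 9-methyl-4-(2-methylpropanoyl)-3,5-dioxodec-8-enoate | COC(=O)CC(=O)C(C(=O)C(C)C)C(=O)CCC=C(C)C
A1 | direct plan | benzene-1,3,5-triol | Oc1cc(O)cc(O)c1
A2 | direct plan | 2-methyl-1-(2,4,6-trihydroxyphenyl)propan-1-one | CC(C)C(=O)c1c(O)cc(O)cc1O
A3 | direct plan | 1-(2,4-dihydroxy-6-methoxyphenyl)-2-methylpropan-1-one | CC(C)C(=O)c1c(O)cc(O)cc1OC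
A4 | direct plan | 1-[2,4-dihydroxy-6-methoxy-3-(3-methylbut-2-en-1-yl)phenyl]-2-methylpropan-1-one | CC(C)C(=O)c1c(O)c(CC=C(C)C)c(O)cc1OC
A5 | direct plan | 6-ethyl-4-hydroxy-5-methyl-2H-pyran-2-one | CCc1oc(=O)cc(O)c1C
A6 | direct plan | 6-ethyl-5-methyl-3-methylidene-2H-pyran-2,4(3H)-dione | CCC1=C(C)C(=O)C(=C)C(=O)O1
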